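**Retrosynthetic overview**
1. The strategy rests on the single cyclohexane ring, numbered here C1 (CH with the side chain), C2 (quaternary, methyl and 4-methylpent-3-enyl), C3 (CHBr), C4, C5 (CH2), C6 (C(CH3)OH). Side chain, C2-methyl and bromine lie on one face at the contiguous C1–C2–C3, and the oxygenated C6 is para to C3, which is the pattern of an endo [4+2] adduct of a 2-oxygenated diene.
2. C3–Br ⇐ axial C3–OH (inversion) ⇐ C3 ketone ⇐ C3–NO2 (Nef); C6 carbinol ⇐ C6 ketone + methylcerium.
3. The ring (the only one, closed in the key step) ⇐ (Z)-2-silyloxydiene 10 (C4=C5–C6=C1) + (E)-nitroalkene 15 (C2=C3), forming C1–C2 and C3–C4.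
4. 10 ⇐ vinyl ketone 9 ⇐ (S)-linalool 1, which supplies the side-chain stereocentre; 15 ⇐ 6-methylhept-5-en-2-one 11 + nitromethane 12.

Key step: step 9

Assumption: the sense of induction of a chiral hydrogen-bond donor on this new substrate class cannot be predicted with confidence. The catalyst enantiomer that leads to nitro ketone 17 would be assigned by a test reaction.
Remark: the enol ether of the diene is made as a triethylsilyl ether, so that it survives purification on deactivated silica and the long reaction under pressure.

**Route**

Step 1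
Reactants: 1 (S)-linalool
Product: 2 (3S)-3,7-dimethyl-3-(triethylsilyloxy)octa-1,6-diene
Conditions: TESOTf, 2,6-lutidine, CH2Cl2, −78 → 0 °C
Reagents that add atoms: triethylsilyl trifluoromethanesulfonate, CC[Si](CC)(CC)OS(=O)(=O)C(F)(F)F
Why: Silyl ether protection of the tertiary allylic alcohol with a silyl triflate and a hindered base should proceed without ionisation, and the (S) stereocentre, which becomes the side-chain carbinol of the target, is not touched.

Step 2
Reactants: 2 (3S)-3,7-dimethyl-3-(triethylsilyloxy)octa-1,6-diene
Product: 4 (4S)-4-methyl-4-(triethylsilyloxy)hex-5-en-1-ol, via aldehyde 3 (not isolated)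
Conditions: O3 (1 equiv, Sudan Red 7B end point), CH2Cl2/MeOH, −78 °C; then NaBH4, −78 → 0 °C
Reagents that add atoms: ozone, [O-][O+]=O
Why: Chemoselective ozonolysis with reductive work-up, in which the electron-rich trisubstituted alkene should be consumed well before the hindered vinyl group next to the silyloxy carbon and borohydride reduces aldehyde 3 in the same flask.

Step 3
Reactants: 4 (4S)-4-methyl-4-(triethylsilyloxy)hex-5-en-1-ol
Product: 5 (3S)-6-bromo-3-methyl-3-(triethylsilyloxy)hex-1-ene
Conditions: CBr4, PPh3, 2,6-lutidine, CH2Cl2, 0 °C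
Reagents that add atoms: tetrabromomethane, BrC(Br)(Br)Br
Why: Appel reaction, an SN2 displacement of the alkoxyphosphonium group at a primary carbon under near-neutral conditions that the tertiary silyl ether should tolerate.

Step 4
Reactants: 5 (3S)-6-bromo-3-methyl-3-(triethylsilyloxy)hex-1-ene; 6 acrolein
Product: 8 (7S)-7-methyl-7-(triethylsilyloxy)nona-1,8-dien-3-ol (both C3 epimers), via Grignard reagent 7 (not isolated)
Conditions: Mg, THF, 40 °C; then 6, −78 °C; H2O
Reagents that add atoms: none
Why: Grignard formation and 1,2-addition to acrolein, chosen because the magnesium reagent (unlike the lithium one) should not draw the silyl group from the tertiary oxygen, and the new carbinol centre is removed by the oxidation of step 5.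

Step 5
Reactants: 8 (7S)-7-methyl-7-(triethylsilyloxy)nona-1,8-dien-3-ol
Product: 9 (7S)-7-methyl-7-(triethylsilyloxy)nona-1,8-dien-3-one
Conditions: Dess–Martin periodinane, CH2Cl2, 0 → 25 °C
Reagents that add atoms: none
Why: Dess–Martin oxidation of the allylic alcohol should give the polymerisation-prone vinyl ketone under mild, non-basic conditions, to be used at once.

Step 6
Reactants: 9 (7S)-7-methyl-7-(triethylsilyloxy)nona-1,8-dien-3-one
Product: 10 (3Z,7S)-7-methyl-3,7-bis(triethylsilyloxy)nona-1,3,8-triene
Conditions: TESOTf, Et3N, Et2O, −78 → 0 °C; filtration through Et3N-deactivated silica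
Reagents that add atoms: triethylsilyl trifluoromethanesulfonate, CC[Si](CC)(CC)OS(=O)(=O)C(F)(F)F
Why: Soft enolisation (silyl triflate and amine) at the only enolisable position, the alpha-prime CH2, should give the cross-conjugated dienol silyl ether as the (Z) isomer, because the alkyl chain then avoids allylic strain with the vinyl group and points outward from the diene.

Step 7
Reactants: 11 6-methylhept-5-en-2-one; 12 nitromethane
Product: 13 2,6-dimethyl-1-nitrohept-5-en-2-ol (racemic)
Conditions: 12 (10 equiv, as solvent), DBU (0.2 equiv), 25 °C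
Reagents that add atoms: none
Why: Henry (nitroaldol) reaction, in which the large excess of nitromethane drives the unfavourable ketone equilibrium; the racemic carbinol centre is destroyed in step 8.

Step 8
Reactants: 13 2,6-dimethyl-1-nitrohept-5-en-2-ol
Product: 15 (E)-2,6-dimethyl-1-nitrohepta-1,5-diene, via mesylate 14 (not isolated)
Conditions: MsCl, i-Pr2NEt, CH2Cl2, −20 → 0 °C; chromatography to remove the (Z) isomer
Reagents that add atoms: none
Why: Mesylation and E1cB elimination through the nitronate should give the conjugated nitroalkene under kinetic control (short contact with base limits deconjugation), and the (E) isomer, with nitro cis to methyl, is isolated by chromatography.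

Step 9
Reactants: 10 (3Z,7S)-7-methyl-3,7-bis(triethylsilyloxy)nona-1,3,8-triene; 15 (E)-2,6-dimethyl-1-nitrohepta-1,5-diene
Product: 17 (2S,3S,4S)-3-methyl-3-(4-methylpent-3-en-1-yl)-2-[(3S)-3-methyl-3-(triethylsilyloxy)pent-4-en-1-yl]-4-nitrocyclohexan-1-one (C6 ketone; side chain at C1, methyl at C2 and nitro at C3 all cis), via silyl enol ether cycloadduct 16 (not isolated)
Conditions: 15 (1.0 equiv), 10 (1.5 equiv), 1,1'-(trans-cyclohexane-1,2-diyl)bis{3-[3,5-bis(trifluoromethyl)phenyl]thiourea} (20 mol %, the enantiomer that delivers 17), toluene, 1.0 GPa, 25 °C; then 0.5 M HCl, THF, 0 °C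
Reagents that add atoms: none
Why: Proposed new method: under pressure the hydrogen-bonded nitroalkene 15 and diene 10 should combine in a concerted but strongly asynchronous [4+2] cycloaddition, the enol ether carbon C1 bonding first to the nitroalkene β-carbon C2 and the vinyl terminus C4 then to the nitronate-like carbon C3, which closes the only ring (C1 to C6) by cycloaddition; dilute acid then turns the C5=C6 silyl enol ether 16 into the C6 ketone. The closest known reaction type is the Diels–Alder reaction of 2-silyloxy- and 2-aminodienes with β-monosubstituted nitroalkenes, also under chiral hydrogen-bond-donor catalysis; new here is the fully substituted β-carbon, whose rate penalty is countered by 1.0 GPa (large negative activation volume for a bond between two hindered carbons) and by the thiourea, which lowers the LUMO and stabilises the nitronate character. Regiochemistry follows from the 2-silyloxy group, which makes C1 the nucleophilic terminus and places nitro para to C6. C2 and C3 take their relative configuration from the (E) alkene (suprafacial addition keeps methyl cis to nitro), and C1 takes its configuration relative to them from the (Z) enol ether, which turns the side chain outward, together with the endo position of nitro and methyl while the longer homoprenyl chain stays exo and clear of the C6 silyloxy group, so that side chain, methyl and nitro end up cis. The step needs endo and facial selectivity: endo is secured by the nitro group and the exo preference of the larger C2 substituent, but the side-chain stereocentre is too remote to choose the diene face, so the absolute sense must come from the C2-symmetric thiourea bound to both nitro oxygens, and the two endo adducts, being diastereomers, can be separated if induction is incomplete. A stepwise Michael–Michael course, or a hetero-[4+2] to a cyclic nitronate followed by [3,3] shift, would converge on the same constitution.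

Step 10
Reactants: 17 nitro ketone (as in step 9)
Product: 18 (1R,2S,3S,4S)-1,3-dimethyl-3-(4-methylpent-3-en-1-yl)-2-[(3S)-3-methyl-3-(triethylsilyloxy)pent-4-en-1-yl]-4-nitrocyclohexan-1-ol (C6 hydroxyl cis to the C1 side chain)
Conditions: MeLi, CeCl3 (anhydrous), THF, −78 °C (MeCeCl2, 3 equiv); then 17, −78 °C; H2O
Reagents that add atoms: methyllithium, [Li]C
Why: Organocerium 1,2-addition, in which the weakly basic reagent should add faster than it enolises C1 or opens the ring by retro-Michael reaction, and should attack C6 equatorially, away from the axial C2 methyl, so that the new hydroxyl is axial and cis to the side chain; any nitronate formed at C3 is a spectator, since C3 is oxidised next.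

Step 11
Reactants: 18 nitro alcohol (as in step 10)
Product: 20 (2S,3S,4R)-4-hydroxy-2,4-dimethyl-2-(4-methylpent-3-en-1-yl)-3-[(3S)-3-methyl-3-(triethylsilyloxy)pent-4-en-1-yl]cyclohexan-1-one (C3 ketone), via sodium nitronate 19 (not isolated)
Conditions: NaOMe, MeOH, 0 °C; then TiCl3 (aq), NH4OAc, H2O/MeOH, pH 5–6, 25 °C
Reagents that add atoms: water, O
Why: Reductive Nef reaction, in which trivalent titanium reduces the nitronate to the imine that hydrolyses to the ketone under buffered conditions that the alkenes, the tertiary alcohol and the tertiary silyl ether should survive; C1 is no longer alpha to a carbonyl, so the base cannot epimerise it.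

Step 12
Reactants: 20 hydroxy ketone (as in step 11)
Product: 21 (2S,3S,4R)-2,4-dimethyl-2-(4-methylpent-3-en-1-yl)-3-[(3S)-3-methyl-3-(triethylsilyloxy)pent-4-en-1-yl]-4-(trimethylsilyloxy)cyclohexan-1-one
Conditions: N-(trimethylsilyl)imidazole, CH2Cl2, 25 → 40 °C
Reagents that add atoms: N-(trimethylsilyl)imidazole, C[Si](C)(C)n1ccnc1
Why: Silyl ether protection with a reagent that silylates hindered tertiary hydroxyls without enolising the ketone; it caps the C6 oxygen, which sits on the face from which it could otherwise displace the C3 leaving group transannularly in step 14.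

Step 13
Reactants: 21 silyloxy ketone (as in step 12)
Product: 22 (1R,2S,3S,4R)-2,4-dimethyl-2-(4-methylpent-3-en-1-yl)-3-[(3S)-3-methyl-3-(triethylsilyloxy)pent-4-en-1-yl]-4-(trimethylsilyloxy)cyclohexan-1-ol (C3 hydroxyl axial, trans to the C2 methyl)
Conditions: K[BH(sBu)3], THF, −78 °C; then NaOH, H2O2, 0 °C
Reagents that add atoms: none
Why: Reduction with a bulky trialkylborohydride, which should attack the C3 ketone equatorially, as it does in cyclohexanones flanked by a quaternary carbon, and so give the axial alcohol on the face opposite to the C2 methyl.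

Step 14
Reactants: 22 axial alcohol (as in step 13)
Product: 24 {[(1R,2S,3S,4S)-4-bromo-1,3-dimethyl-3-(4-methylpent-3-en-1-yl)-2-[(3S)-3-methyl-3-(triethylsilyloxy)pent-4-en-1-yl]cyclohexyl]oxy}trimethylsilane (bromine equatorial, cis to the C2 methyl), via triflate 23 (not isolated)
Conditions: Tf2O, 2,6-di-tert-butyl-4-methylpyridine, CH2Cl2, −40 → 0 °C; then Bu4NBr, toluene, 25 → 50 °C
Reagents that add atoms: tetrabutylammonium bromide, CCCC[N+](CCCC)(CCCC)CCCC.[Br-]
Why: Triflation and SN2 displacement by bromide with inversion should turn the axial alcohol into the equatorial bromide, the non-nucleophilic base, the soluble bromide and the non-polar solvent being chosen to keep ionisation of the neopentyl-type triflate behind direct substitution.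

Step 15
Reactants: 24 bromide bis-silyl ether (as in step 14)
Product: 25 (1R,2S,3S,4S)-4-bromo-2-[(3S)-3-hydroxy-3-methylpent-4-en-1-yl]-1,3-dimethyl-3-(4-methylpent-3-en-1-yl)cyclohexan-1-ol (CNP0237376.1)
Conditions: HF·pyridine, pyridine, THF, 0 → 25 °C
Reagents that add atoms: none
Why: Fluoride-mediated desilylation under buffered conditions should free both tertiary alcohols without elimination of the equatorial bromide, which has no antiperiplanar hydrogen.

**Compound list**
1 | (S)-linalool | C=C[C@@](C)(O)CCC=C(C)C | starting material
2 | (3S)-3,7-dimethyl-3-(triethylsilyloxy)octa-1,6-diene | C=C[C@@](C)(O[Si](CC)(CC)CC)CCC=C(C)C | intermediate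
3 | (4S)-4-methyl-4-(triethylsilyloxy)hex-5-enal | C=C[C@@](C)(O[Si](CC)(CC)CC)CCC=O | intermediate
4 | (4S)-4-methyl-4-(triethylsilyloxy)hex-5-en-1-ol | C=C[C@@](C)(O[Si](CC)(CC)CC)CCCO | intermediate
5 | (3S)-6-bromo-3-methyl-3-(triethylsilyloxy)hex-1-ene | C=C[C@@](C)(O[Si](CC)(CC)CC)CCCBr | intermediate
6 | acrolein | C=CC=O | starting material
7 | [(4S)-4-methyl-4-(triethylsilyloxy)hex-5-en-1-yl]magnesium bromide | C=C[C@@](C)(O[Si](CC)(CC)CC)CCC[Mg]Br | intermediate
8 | (7S)-7-methyl-7-(triethylsilyloxy)nona-1,8-dien-3-ol (both C3 epimers) | C=C[C@@](C)(O[Si](CC)(CC)CC)CCCC(O)C=C | intermediate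
9 | (7S)-7-methyl-7-(triethylsilyloxy)nona-1,8-dien-3-one | C=C[C@@](C)(O[Si](CC)(CC)CC)CCCC(=O)C=C | intermediate
10 | (3Z,7S)-7-methyl-3,7-bis(triethylsilyloxy)nona-1,3,8-triene | C=C/C(O[Si](CC)(CC)CC)=C/CC[C@](C)(O[Si](CC)(CC)CC)C=C | intermediate
11 | 6-methylhept-5-en-2-one | CC(=O)CCC=C(C)C | starting material
12 | nitromethane | C[N+](=O)[O-] | starting material
13 | 2,6-dimethyl-1-nitrohept-5-en-2-ol (racemic) | CC(C)=CCCC(C)(O)C[N+](=O)[O-] | intermediate
14 | 2,6-dimethyl-1-nitrohept-5-en-2-yl methanesulfonate | CC(C)=CCCC(C)(C[N+](=O)[O-])OS(C)(=O)=O | intermediate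
15 | (E)-2,6-dimethyl-1-nitrohepta-1,5-diene | CC(C)=CCC/C(C)=C/[N+](=O)[O-] | intermediate
16 | triethylsilyl enol ether (C5=C6) of nitro ketone 17, side chain, C2-methyl and nitro cis | C=C[C@@](C)(O[Si](CC)(CC)CC)CC[C@H]1[C@](C)(CCC=C(C)C)[C@@H]([N+](=O)[O-])CC=C1O[Si](CC)(CC)CC | intermediate
17 | (2S,3S,4S)-3-methyl-3-(4-methylpent-3-en-1-yl)-2-[(3S)-3-methyl-3-(triethylsilyloxy)pent-4-en-1-yl]-4-nitrocyclohexan-1-one | C=C[C@@](C)(O[Si](CC)(CC)CC)CC[C@H]1[C@](C)(CCC=C(C)C)[C@@H]([N+](=O)[O-])CCC1=O | intermediate
18 | (1R,2S,3S,4S)-1,3-dimethyl-3-(4-methylpent-3-en-1-yl)-2-[(3S)-3-methyl-3-(triethylsilyloxy)pent-4-en-1-yl]-4-nitrocyclohexan-1-ol | C=C[C@@](C)(O[Si](CC)(CC)CC)CC[C@H]1[C@](C)(CCC=C(C)C)[C@@H]([N+](=O)[O-])CC[C@@]1(C)O | intermediate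
19 | sodium nitronate of 18 (C3 aci-nitro salt) | C=C[C@@](C)(O[Si](CC)(CC)CC)CC[C@H]1[C@](C)(CCC=C(C)C)C(=[N+]([O-])[O-])CC[C@@]1(C)O.[Na+] | intermediate
20 | (2S,3S,4R)-4-hydroxy-2,4-dimethyl-2-(4-methylpent-3-en-1-yl)-3-[(3S)-3-methyl-3-(triethylsilyloxy)pent-4-en-1-yl]cyclohexan-1-one | C=C[C@@](C)(O[Si](CC)(CC)CC)CC[C@H]1[C@](C)(CCC=C(C)C)C(=O)CC[C@@]1(C)O | intermediate
21 | (2S,3S,4R)-2,4-dimethyl-2-(4-methylpent-3-en-1-yl)-3-[(3S)-3-methyl-3-(triethylsilyloxy)pent-4-en-1-yl]-4-(trimethylsilyloxy)cyclohexan-1-one | C=C[C@@](C)(O[Si](CC)(CC)CC)CC[C@H]1[C@](C)(CCC=C(C)C)C(=O)CC[C@@]1(C)O[Si](C)(C)C | intermediate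
22 | (1R,2S,3S,4R)-2,4-dimethyl-2-(4-methylpent-3-en-1-yl)-3-[(3S)-3-methyl-3-(triethylsilyloxy)pent-4-en-1-yl]-4-(trimethylsilyloxy)cyclohexan-1-ol | C=C[C@@](C)(O[Si](CC)(CC)CC)CC[C@H]1[C@](C)(CCC=C(C)C)[C@H](O)CC[C@@]1(C)O[Si](C)(C)C | intermediate
23 | trifluoromethanesulfonate of 22 (axial C3 triflate) | C=C[C@@](C)(O[Si](CC)(CC)CC)CC[C@H]1[C@](C)(CCC=C(C)C)[C@H](OS(=O)(=O)C(F)(F)F)CC[C@@]1(C)O[Si](C)(C)C | intermediate
24 | {[(1R,2S,3S,4S)-4-bromo-1,3-dimethyl-3-(4-methylpent-3-en-1-yl)-2-[(3S)-3-methyl-3-(triethylsilyloxy)pent-4-en-1-yl]cyclohexyl]oxy}trimethylsilane | C=C[C@@](C)(O[Si](CC)(CC)CC)CC[C@H]1[C@](C)(CCC=C(C)C)[C@@H](Br)CC[C@@]1(C)O[Si](C)(C)C | intermediate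
25 | (1R,2S,3S,4S)-4-bromo-2-[(3S)-3-hydroxy-3-methylpent-4-en-1-yl]-1,3-dimethyl-3-(4-methylpent-3-en-1-yl)cyclohexan-1-ol | C=C[C@@](C)(O)CC[C@H]1[C@](C)(CCC=C(C)C)[C@@H](Br)CC[C@@]1(C)O | target

**Step count**
Total: 15 steps. Longest linear sequence: 13 steps (steps 1–6, then 9–15); the nitroalkene branch is steps 7–8.

**Steps most likely to fail**

1. Step 9 (the step that goes beyond known chemistry). The cycloaddition may be too slow because the first bond joins a substituted diene terminus to a fully substituted nitroalkene carbon. The dienol ether may be protodesilylated by the hydrogen-bond donor during the long reaction. The catalyst may discriminate poorly between the two diene faces.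
Fallback: this sets out from vinyl ketone 9 and nitroalkene 15 and returns to the route at nitro ketone 17, building the ring in two known operations. Deprotonation of 9 at the alpha-prime CH2 with LiN(iPr)2 (THF, −78 °C) and Michael addition of the lithium dienolate to 15 should proceed through a chelated synclinal transition state of the same topicity as the endo cycloaddition. Quenching with AcOH at −78 °C should give the open-chain nitro enone F1. Catalytic tetramethylguanidine in MeCN at 0 °C should then close the ring by 6-endo-trig addition of the nitronate carbon C3 to the enone terminus C4, leaving nitro equatorial in 17. This sequence has no control of absolute ring configuration, so 17 would be separated from its diastereomer of opposite ring configuration by preparative HPLC.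

2. Step 14. Substitution at C3 is slowed by the neighbouring quaternary carbon. E2 loss of the antiperiplanar C4 hydrogen, 1,2-shift of the antiperiplanar C2 methyl, or capture of a developing cation by the homoprenyl alkene may outrun it.
Fallback: this sets out from alcohol 22 and returns at bromide 24 without a new isolated compound. An Appel reaction directly on 22 (CBr4, P(n-C8H17)3, toluene, 60 °C) replaces the preformed sulfonate by an alkoxyphosphonium bromide ion pair. The leaving group is then weaker and less prone to ionise, and bromide is delivered from within the ion pair with inversion.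

3. Step 11. Reduction of the hindered nitronate may stall at the oxime. Drift to low pH may strip the tertiary silyl ether or dehydrate the C6 alcohol.
Fallback: this sets out from nitro alcohol 18 and returns at hydroxy ketone 20. The nitro group is reduced only as far as the oxime with Sn(SPh)2 (divalent tin), PhSH and Et3N in MeCN at 25 °C, which should give the ketoxime F2. The oxime is then exchanged onto aqueous glyoxylic acid (NaOAc, THF/H2O, 25 °C) to release 20 under near-neutral conditions.

**Further compounds**
F1 | step 9 | open-chain nitro enone, (4S)-configured at C1 and C2 as in 17: 4-[1-nitro-2,6-dimethylhept-5-en-2-yl]-substituted (7S)-7-methyl-7-(triethylsilyloxy)nona-1,8-dien-3-one | C=C[C@@](C)(O[Si](CC)(CC)CC)CC[C@H](C(=O)C=C)[C@](C)(CCC=C(C)C)C[N+](=O)[O-]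
F0 | step 14 | none | none
F2 | step 11 | C3 ketoxime of hydroxy ketone 20 | C=C[C@@](C)(O[Si](CC)(CC)CC)CC[C@H]1[C@](C)(CCC=C(C)C)C(=NO)CC[C@@]1(C)O
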